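**Assumption:** Aspidin as drawn has no stereocentres (the gem-dimethyl carbon is not stereogenic), so it is achiral and the "single enantiomer" requirement does not apply; the SMILES is one enol tautomer of the target.

## Retrosynthetic overview

1. The obvious disconnection (joining two finished monomers with formaldehyde) is avoided. The bridging CH2 is instead the existing C-methyl group of trione 5, activated oxidatively to an exo-methylene trione and captured by phenol 9 (C–H/C–H cross-coupling).
2. Both halves come from one intermediate, 3: dearomative C,C-dimethylation gives 5; protect/O-methylate/deprotect gives pseudo-aspidinol 9.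
3. Intermediate 3 comes from Friedel–Crafts butyrylation of 2,4,6-trihydroxytoluene.
4. Ring order: no ring is built. The aromatic ring is purchased, and the filicinic (cyclohexadienone) ring arises by dearomatising that same arene (step 2) before the final coupling.

## Route

**Step 1**
Reactants: 1 (2-methylbenzene-1,3,5-triol); 2 (butanoyl chloride)
Product: 3, 1-(2,4,6-trihydroxy-3-methylphenyl)butan-1-one
Conditions: AlCl3 (3.5 equiv), PhNO2/CH2Cl2, 0 → 45 °C; then ice/1 M HCl
Reagents that add atoms: butanoyl chloride, CCCC(=O)Cl
Why: Friedel–Crafts acylation; the two free ring positions are symmetry-equivalent, so only one mono-ketone can form, and the new acyl group deactivates the ring toward a second acylation.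

**Step 2**
Reactants: 3; 4 (iodomethane)
Product: 5, 2-butanoyl-3,5-dihydroxy-4,6,6-trimethylcyclohexa-2,4-dien-1-one
Conditions: NaOMe (3.2 equiv), MeI (2.2 equiv), MeOH, 0 °C → rt; then 1 M HCl
Reagents that add atoms: iodomethane, CI (two methyl groups)
Why: Dearomative C-methylation of the acylphloroglucinol polyanion (the classical filicinic-acid alkylation); both possible orders of the two C-methylations converge on the same gem-dimethyl/mono-methyl trione, and limiting MeI keeps down the inert tetramethyl by-product.

**Step 3**
Reactants: 3; 6 (benzyl bromide)
Product: 7, 1-[4,6-bis(benzyloxy)-2-hydroxy-3-methylphenyl]butan-1-one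
Conditions: BnBr (2.05 equiv), K2CO3 (2.2 equiv), acetone, rt → 40 °C
Reagents that add atoms: benzyl bromide, BrCc1ccccc1 (two benzyl groups)
Why: Williamson etherification; the 4-OH (para to C=O, most acidic, not chelated) and the less hindered 6-OH react, while the 2-OH, pushed by the adjacent methyl into the strongest hydrogen bond with the ketone, stays free.

**Step 4**
Reactants: 7; 4 (iodomethane)
Product: 8, 1-[4,6-bis(benzyloxy)-2-methoxy-3-methylphenyl]butan-1-one
Conditions: MeI (5 equiv), K2CO3, DMF, 60 °C
Reagents that add atoms: iodomethane, CI
Why: Forcing Williamson O-methylation of the only remaining (chelated, hindered) phenol; benzyl ethers and the aryl ketone are inert, and with no other free OH, C-alkylation does not compete.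

**Step 5**
Reactants: 8
Product: 9, 1-(4,6-dihydroxy-2-methoxy-3-methylphenyl)butan-1-one (pseudo-aspidinol)
Conditions: H2 (1 atm), 10% Pd/C, EtOAc/MeOH, rt
Reagents that add atoms: none
Why: Hydrogenolysis of the two benzyl ethers; the methyl ether and the electron-rich (vinylogous-ester-like) aryl ketone are not reduced under these mild conditions.

**Step 6 (key step)**
Reactants: 5; 9 (1.5 equiv)
Product: 10, aspidin: 2-butanoyl-4-[(5-butanoyl-2,6-dihydroxy-4-methoxy-3-methylphenyl)methyl]-3,5-dihydroxy-6,6-dimethylcyclohexa-2,4-dien-1-one (achiral)
Conditions: TEMPO (1.2 equiv), Ag2O (1.5 equiv), THF, 0 °C → rt, dark; then 1 M HCl work-up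
Reagents that add atoms: none
Why: Proposed new method: Ag2O oxidises the acidic enol of 5 to a stabilised radical that TEMPO traps at the methyl-bearing carbon, loss of TEMPO–H gives the exo-methylene trione (an o-quinone-methide equivalent), and phenol 9 adds through its only free ring carbon in a Friedel–Crafts-type Michael addition, then re-enolises and rearomatises to aspidin with no homodimers possible; the closest known reactions are Ag2O/TEMPO oxidation of the isobutyryl analogue of 5 to the same methide (trapped by alkenes in hetero-Diels–Alder reactions) and Michael addition of acylphloroglucinols to alkylidene triketones.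

## Compound list

1 | 2-methylbenzene-1,3,5-triol (2,4,6-trihydroxytoluene) | Cc1c(O)cc(O)cc1O | starting material
2 | butanoyl chloride | CCCC(=O)Cl | starting material
3 | 1-(2,4,6-trihydroxy-3-methylphenyl)butan-1-one | CCCC(=O)c1c(O)cc(O)c(C)c1O | intermediate
4 | iodomethane | CI | starting material
5 | 2-butanoyl-3,5-dihydroxy-4,6,6-trimethylcyclohexa-2,4-dien-1-one | CCCC(=O)C1=C(O)C(C)=C(O)C(C)(C)C1=O | intermediate
6 | benzyl bromide | BrCc1ccccc1 | starting material
7 | 1-[4,6-bis(benzyloxy)-2-hydroxy-3-methylphenyl]butan-1-one | CCCC(=O)c1c(OCc2ccccc2)cc(OCc2ccccc2)c(C)c1O | intermediate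
8 | 1-[4,6-bis(benzyloxy)-2-methoxy-3-methylphenyl]butan-1-one | CCCC(=O)c1c(OCc2ccccc2)cc(OCc2ccccc2)c(C)c1OC | intermediate
9 | 1-(4,6-dihydroxy-2-methoxy-3-methylphenyl)butan-1-one (pseudo-aspidinol) | CCCC(=O)c1c(O)cc(O)c(C)c1OC | intermediate
10 | aspidin (achiral) | CCCC(=O)C1=C(O)C(Cc2c(O)c(C)c(OC)c(C(=O)CCC)c2O)=C(O)C(C)(C)C1=O | target

## Summary

Total steps: 6. Longest linear sequence: 5 (1 → 3 → 7 → 8 → 9 → 10); the 3 → 5 branch is one step.

Steps most likely to fail, with fallbacks:

1. **Step 6 (oxidative methide coupling).** Ag2O may oxidise phenol 9 or over-oxidise the doubly activated CH2 of the product, and the methide may dimerise. Fallback: drop the oxidation. Formylate 9 at its free ring carbon (POCl3/DMF) and join the aldehyde to butyrylfilicinic acid by reductive Knoevenagel alkylation (Hantzsch ester, proline), so the bridge carbon comes in as an aryl aldehyde.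
2. **Step 3 (2-OH versus 6-OH discrimination in the bis-benzylation).** The regioisomeric dibenzyl ether may form in significant amounts. Fallback: avoid differentiating the hydroxyls. Acylate an arene that already carries the O-methyl group (Hoesch reaction of 5-methoxy-4-methylbenzene-1,3-diol with butyronitrile, ZnCl2/HCl) and separate pseudo-aspidinol from its regioisomer aspidinol.
3. **Step 2 (controlling the degree of C-methylation).** Under- and over-methylated triones may dominate. Fallback: acylate after dearomatisation. Prepare 3,5-dihydroxy-2,6,6-trimethylcyclohexa-2,4-dien-1-one first, O-butyrylate it, and induce cyanide/DMAP-mediated O→C acyl migration to give 5.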